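**Plan**

1. Cuts: (a) the C-2′–C-3′ single bond between the first and second double bond of the hepta-1,3,5-trienyl chain. It separates a vinyl group on the quaternary carbinol C-5 of the 7-oxabicyclo[4.1.0]hept-3-en-2-one ring from a 2,4-dienamide, so each half can carry a preformed E-alkene terminus (Sn, I) and the two unprotected halves are joined last. (b) The ring C-3–N enamide bond. (c) The C-5–alkyne bond. (d) The two side-chain amide bonds and their olefins.
2. Forward: the six-membered ring is bought as a quinone monoketal. A norbornene ring is fused on by Diels–Alder reaction as a temporary template, the oxirane ring is closed and the carbinol made on it, and the template ring is removed by retro-Diels–Alder reaction. Then follow α-iodination, amidation with the upper chain, desilylation, hydrostannation and coupling with the lower chain.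
3. Stereochemistry: the absolute sense comes from one catalytic enantioselective Diels–Alder reaction. Oxirane (C-1, C-6) and carbinol (C-5) are relayed from the template by two convex-face attacks, which places the hydroxyl trans to the oxirane oxygen (direct addition to a monocyclic epoxyketone would place it cis). The four template stereocentres are then erased.
4. C-4 (R) of the octenoyl chain comes from an oxazolidinone-directed enolate methylation. The E double bonds come from Wittig and Takai olefinations, syn-hydrostannation and a stereoretentive coupling.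

Key step: step 19

Assumption: the (R)-BINOL–titanium catalyst of step 10 is taken to give the cycloadduct in the absolute sense drawn; should the sense prove opposite, (S)-BINOL is used and nothing else changes.

**Route**

Step 1
Reactants: 1 (R)-4-benzyloxazolidin-2-one; 2 hexanoyl chloride
Product: 3 (R)-4-benzyl-3-hexanoyloxazolidin-2-one
Conditions: n-BuLi, THF, −78 °C; then 2, −78 → 0 °C
Reagents that add atoms: none
Why: N-acylation of the lithiated oxazolidinone by the acid chloride attaches the auxiliary for an Evans alkylation and creates no stereocentre.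

Step 2
Reactants: 3
Product: 4 (R)-4-benzyl-3-[(R)-2-methylhexanoyl]oxazolidin-2-one
Conditions: NaN(SiMe3)2, THF, −78 °C; MeI, −78 → −40 °C
Reagents that add atoms: iodomethane, CI
Why: Evans asymmetric alkylation, in which the chelated (Z)-sodium enolate is methylated on the face opposite the benzyl group, which sets the new centre as R (the later C-4 of the octenoyl chain).

Step 3
Reactants: 4
Product: 5 (R)-2-methylhexan-1-ol
Conditions: LiBH4, H2O (1 equiv), Et2O, 0 °C
Reagents that add atoms: none
Why: reductive cleavage of the N-acyloxazolidinone by borohydride should give the primary alcohol without touching the α-stereocentre and return the auxiliary.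

Step 4
Reactants: 5; 6 (carbamoylmethylene)triphenylphosphorane
Product: 8 (R,E)-4-methyloct-2-enamide, via (R)-2-methylhexanal 7 (not isolated)
Conditions: Dess–Martin periodinane, CH2Cl2, 0 °C → rt; then 6, rt
Reagents that add atoms: none
Why: Dess–Martin oxidation followed in the same flask by a Wittig reaction of the stabilised ylide should give the E-enamide, and immediate trapping of the α-branched aldehyde under non-basic conditions should preserve the stereocentre.

Step 5
Reactants: 9 cyclopentane-1,3-dione
Product: 10 2-(hydroxyimino)cyclopentane-1,3-dione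
Conditions: NaNO2, aq. HCl, 0 °C
Reagents that add atoms: sodium nitrite, [Na+].[O-]N=O
Why: C-nitrosation of the enolised 1,3-dione at its active methylene, followed by tautomerisation to the oxime.

Step 6
Reactants: 10
Product: 11 2-amino-3-hydroxycyclopent-2-en-1-one hydrochloride
Conditions: H2 (1 atm), 10% Pd/C, HCl, MeOH, rt
Reagents that add atoms: hydrogen chloride, Cl
Why: catalytic hydrogenation of the oxime in acid should give the α-amino dione as its enolised hydrochloride, a form that cannot self-condense.

Step 7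
Reactants: 12 ethyl (E)-4-oxobut-2-enoate
Product: 13 ethyl (2E,4E)-5-iodopenta-2,4-dienoate
Conditions: CHI3, CrCl2, THF, 0 °C
Reagents that add atoms: iodoform, IC(I)I
Why: Takai olefination, in which the geminal dichromium species from iodoform adds to the aldehyde and eliminates to the E-vinyl iodide while the existing E-enoate is untouched.

Step 8
Reactants: 13
Product: 14 (2E,4E)-5-iodopenta-2,4-dienoic acid
Conditions: LiOH, THF–H2O, 0 °C; then 1 M HCl
Reagents that add atoms: lithium hydroxide, [Li+].[OH-]
Why: saponification of the ethyl ester under mild conditions that should leave the dienyl iodide and both double-bond geometries intact.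

Step 9
Reactants: 14; 11
Product: 16 (2E,4E)-N-(2-hydroxy-5-oxocyclopent-1-en-1-yl)-5-iodopenta-2,4-dienamide, via (2E,4E)-5-iodopenta-2,4-dienoyl chloride 15 (not isolated)
Conditions: (COCl)2, DMF (cat.), CH2Cl2, 0 °C; then 11, Et3N, CH2Cl2, 0 °C → rt
Reagents that add atoms: none
Why: amide formation through the acid chloride, in which the liberated amine of the enolised aminodione is acylated and any enol ester formed should pass its acyl group on to nitrogen under the basic conditions.

Step 10
Reactants: 17 4,4-dimethoxycyclohexa-2,5-dien-1-one; 18 cyclopenta-1,3-diene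
Product: 19 (1R,4S,4aR,8aS)-8,8-dimethoxy-1,4,4a,8a-tetrahydro-1,4-methanonaphthalen-5(8H)-one (endo adduct)
Conditions: (R)-BINOL, TiCl2(OiPr)2 (10 mol %), 4 Å MS, CH2Cl2, −30 °C
Reagents that add atoms: none
Why: catalytic enantioselective endo Diels–Alder reaction of a quinone monoketal, in which the chiral titanium Lewis acid bound to the carbonyl selects one of the two enantiotopic faces of an enone double bond and so sets the four stereocentres of the norbornene template in one absolute sense.

Step 11
Reactants: 19
Product: 20 (1R,4S,4aR,6R,7S,8aS)-6,7-epoxy-8,8-dimethoxy-1,4,4a,6,7,8a-hexahydro-1,4-methanonaphthalen-5(8H)-one (oxirane on the convex face, cis to H-4a and H-8a)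
Conditions: 30% H2O2, NaOH, MeOH, 0 °C
Reagents that add atoms: hydrogen peroxide, OO
Why: Weitz–Scheffer epoxidation of the remaining enone, in which hydroperoxide adds to the convex face of the folded endo adduct because the concave face is covered by the etheno bridge, so that C-6 and C-7 are set from the template.

Step 12
Reactants: 20; 21 ethynyltrimethylsilane
Product: 22 (1R,4S,4aR,5S,6R,7S,8aS)-6,7-epoxy-8,8-dimethoxy-5-[(trimethylsilyl)ethynyl]-1,4,4a,5,6,7,8,8a-octahydro-1,4-methanonaphthalen-5-ol (alkynyl cis and hydroxyl trans to the oxirane oxygen)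
Conditions: 21, n-BuLi, THF, −78 °C; then 20, −78 °C; AcOH quench at −78 °C
Reagents that add atoms: none
Why: 1,2-addition of the lithium acetylide to the ketone from the convex face, the face of the oxirane oxygen, because the concave face is blocked by the etheno bridge, which sets the carbinol with the hydroxyl trans to the oxirane oxygen.

Step 13
Reactants: 22
Product: 23 (1R,4S,4aR,5S,6R,7S,8aS)-6,7-epoxy-5-hydroxy-5-[(trimethylsilyl)ethynyl]-1,4,4a,5,6,7-hexahydro-1,4-methanonaphthalen-8(8aH)-one (locants as in 22)
Conditions: montmorillonite K10, wet CH2Cl2, rt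
Reagents that add atoms: water, O
Why: mild acid-catalysed hydrolysis of the dimethyl ketal on the clay, which oxirane, silylalkyne and tertiary alcohol should survive.

Step 14
Reactants: 23
Product: 24 (1S,5S,6R)-5-hydroxy-5-[(trimethylsilyl)ethynyl]-7-oxabicyclo[4.1.0]hept-3-en-2-one
Conditions: Ph2O, 230 °C, 20 min, N2 stream
Reagents that add atoms: none
Why: retro-Diels–Alder reaction, in which loss of cyclopentadiene regenerates the enone double bond and erases the four template stereocentres while the three centres set from them are untouched.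

Step 15
Reactants: 24
Product: 25 (1S,5S,6R)-5-hydroxy-3-iodo-5-[(trimethylsilyl)ethynyl]-7-oxabicyclo[4.1.0]hept-3-en-2-one
Conditions: I2, pyridine, CH2Cl2, 0 °C → rt
Reagents that add atoms: iodine, II
Why: amine-mediated α-iodination of the enone (conjugate addition of pyridine, iodination of the enolate, elimination of pyridine), which can occur only at C-3 and affects no stereocentre.

Step 16
Reactants: 25; 8
Product: 26 (2E,4R)-N-[(1S,5S,6R)-5-hydroxy-2-oxo-5-[(trimethylsilyl)ethynyl]-7-oxabicyclo[4.1.0]hept-3-en-3-yl]-4-methyloct-2-enamide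
Conditions: CuI (10 mol %), N,N′-dimethylethylenediamine (20 mol %), Cs2CO3, THF, 45 °C
Reagents that add atoms: none
Why: copper-catalysed Goldberg-type N-vinylation of the primary amide by the activated α-iodoenone, with a carbonate base too weak to ionise the tertiary alcohol appreciably and a silyl cap that keeps the alkyne out of the copper chemistry.

Step 17
Reactants: 26
Product: 27 (2E,4R)-N-[(1S,5S,6R)-5-ethynyl-5-hydroxy-2-oxo-7-oxabicyclo[4.1.0]hept-3-en-3-yl]-4-methyloct-2-enamide
Conditions: TBAF, AcOH, THF, 0 °C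
Reagents that add atoms: none
Why: fluoride-induced protodesilylation of the alkynylsilane, buffered with acetic acid to spare the base-sensitive epoxyketone.

Step 18
Reactants: 27
Product: 28 (2E,4R)-N-[(1S,5S,6R)-5-hydroxy-2-oxo-5-[(E)-2-(tributylstannyl)ethenyl]-7-oxabicyclo[4.1.0]hept-3-en-3-yl]-4-methyloct-2-enamide
Conditions: Bu3SnH (slow addition), PdCl2(PPh3)2 (3 mol %), THF, 0 °C
Reagents that add atoms: tributyltin hydride, CCCC[SnH](CCCC)CCCC
Why: palladium-catalysed syn-hydrostannation of the terminal alkyne, which should place tin on the terminal carbon, away from the quaternary carbinol, and so give the E-vinylstannane faster than the hindered trisubstituted enone is reduced.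

Step 19
Reactants: 28; 16
Product: 29 (2E,4R)-N-[(1S,5R,6R)-5-hydroxy-5-[(1E,3E,5E)-7-[(2-hydroxy-5-oxocyclopent-1-en-1-yl)amino]-7-oxohepta-1,3,5-trien-1-yl]-2-oxo-7-oxabicyclo[4.1.0]hept-3-en-3-yl]-4-methyloct-2-enamide
Conditions: PdCl2(MeCN)2 (10 mol %), DMF, rt, dark
Reagents that add atoms: none
Why: Stille–Migita cross-coupling: zerovalent palladium, formed in the flask from PdCl2(MeCN)2 and the stannane, inserts into the C–I bond of 16, the vinyl group passes from tin in 28 to palladium, and reductive elimination forms the C-2′–C-3′ single bond of the trienyl chain. The closest known reaction type is the ligand-free vinyl–vinyl Stille coupling of a γ-hydroxy vinylstannane with a halodienamide in DMF. No ring is closed and no stereocentre is created, so the event only has to respect those already present. Both termini are stereodefined beforehand (E-stannane from the syn-hydrostannation, E,E-iodide from the E-enoate starting material and the Takai olefination) and every elementary step proceeds with retention, so the all-E triene follows from the partners. The selectivity needed is chemoselectivity on an unprotected substrate: the neutral conditions at room temperature should leave the tertiary alcohol trans to the oxirane (prone to Payne-type epoxide migration under base), the enaminone and the acidic enol of the cyclopentenone untouched, and only the C–I and C–Sn bonds react with palladium. Steric hindrance at the quaternary carbinol is remote from the terminal vinyl carbon, so transmetalation should be unimpeded.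

**Compound list**

1 | (R)-4-benzyloxazolidin-2-one | O=C1N[C@H](Cc2ccccc2)CO1 | starting material
2 | hexanoyl chloride | CCCCCC(Cl)=O | starting material
3 | (R)-4-benzyl-3-hexanoyloxazolidin-2-one | CCCCCC(=O)N1[C@H](Cc2ccccc2)COC1=O | intermediate
4 | (R)-4-benzyl-3-[(R)-2-methylhexanoyl]oxazolidin-2-one | CCCC[C@@H](C)C(=O)N1[C@H](Cc2ccccc2)COC1=O | intermediate
5 | (R)-2-methylhexan-1-ol | CCCC[C@@H](C)CO | intermediate
6 | (carbamoylmethylene)triphenylphosphorane | NC(=O)C=P(c1ccccc1)(c1ccccc1)c1ccccc1 | starting material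
7 | (R)-2-methylhexanal (formed in the flask) | CCCC[C@@H](C)C=O | intermediate
8 | (R,E)-4-methyloct-2-enamide | CCCC[C@@H](C)/C=C/C(N)=O | intermediate
9 | cyclopentane-1,3-dione | O=C1CCC(=O)C1 | starting material
10 | 2-(hydroxyimino)cyclopentane-1,3-dione | ON=C1C(=O)CCC1=O | intermediate
11 | 2-amino-3-hydroxycyclopent-2-en-1-one hydrochloride | Cl.NC1=C(O)CCC1=O | intermediate
12 | ethyl (E)-4-oxobut-2-enoate | CCOC(=O)/C=C/C=O | starting material
13 | ethyl (2E,4E)-5-iodopenta-2,4-dienoate | CCOC(=O)/C=C/C=C/I | intermediate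
14 | (2E,4E)-5-iodopenta-2,4-dienoic acid | OC(=O)/C=C/C=C/I | intermediate
15 | (2E,4E)-5-iodopenta-2,4-dienoyl chloride (formed in the flask) | ClC(=O)/C=C/C=C/I | intermediate
16 | (2E,4E)-N-(2-hydroxy-5-oxocyclopent-1-en-1-yl)-5-iodopenta-2,4-dienamide | O=C(/C=C/C=C/I)NC1=C(O)CCC1=O | intermediate
17 | 4,4-dimethoxycyclohexa-2,5-dien-1-one | COC1(OC)C=CC(=O)C=C1 | starting material
18 | cyclopenta-1,3-diene (distilled from its commercial dimer before use) | C1C=CC=C1 | starting material
19 | (1R,4S,4aR,8aS)-8,8-dimethoxy-1,4,4a,8a-tetrahydro-1,4-methanonaphthalen-5(8H)-one, endo adduct | O=C1C=CC(OC)(OC)[C@@H]2[C@H]1[C@@H]3C=C[C@H]2C3 | intermediate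
20 | (1R,4S,4aR,6R,7S,8aS)-6,7-epoxy-8,8-dimethoxy-1,4,4a,6,7,8a-hexahydro-1,4-methanonaphthalen-5(8H)-one, oxirane cis to H-4a and H-8a | O=C1[C@@H]4O[C@@H]4C(OC)(OC)[C@@H]2[C@H]1[C@@H]3C=C[C@H]2C3 | intermediate
21 | ethynyltrimethylsilane | C[Si](C)(C)C#C | starting material
22 | (1R,4S,4aR,5S,6R,7S,8aS)-6,7-epoxy-8,8-dimethoxy-5-[(trimethylsilyl)ethynyl]-1,4,4a,5,6,7,8,8a-octahydro-1,4-methanonaphthalen-5-ol | C[Si](C)(C)C#C[C@]1(O)[C@@H]4O[C@@H]4C(OC)(OC)[C@@H]2[C@H]1[C@@H]3C=C[C@H]2C3 | intermediate
23 | (1R,4S,4aR,5S,6R,7S,8aS)-6,7-epoxy-5-hydroxy-5-[(trimethylsilyl)ethynyl]-1,4,4a,5,6,7-hexahydro-1,4-methanonaphthalen-8(8aH)-one | C[Si](C)(C)C#C[C@]1(O)[C@@H]4O[C@@H]4C(=O)[C@@H]2[C@H]1[C@@H]3C=C[C@H]2C3 | intermediate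
24 | (1S,5S,6R)-5-hydroxy-5-[(trimethylsilyl)ethynyl]-7-oxabicyclo[4.1.0]hept-3-en-2-one | C[Si](C)(C)C#C[C@]1(O)[C@@H]2O[C@@H]2C(=O)C=C1 | intermediate
25 | (1S,5S,6R)-5-hydroxy-3-iodo-5-[(trimethylsilyl)ethynyl]-7-oxabicyclo[4.1.0]hept-3-en-2-one | C[Si](C)(C)C#C[C@]1(O)[C@@H]2O[C@@H]2C(=O)C(I)=C1 | intermediate
26 | (2E,4R)-N-[(1S,5S,6R)-5-hydroxy-2-oxo-5-[(trimethylsilyl)ethynyl]-7-oxabicyclo[4.1.0]hept-3-en-3-yl]-4-methyloct-2-enamide | CCCC[C@@H](C)/C=C/C(=O)NC1=C[C@](O)(C#C[Si](C)(C)C)[C@@H]2O[C@@H]2C1=O | intermediate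
27 | (2E,4R)-N-[(1S,5S,6R)-5-ethynyl-5-hydroxy-2-oxo-7-oxabicyclo[4.1.0]hept-3-en-3-yl]-4-methyloct-2-enamide | CCCC[C@@H](C)/C=C/C(=O)NC1=C[C@](O)(C#C)[C@@H]2O[C@@H]2C1=O | intermediate
28 | (2E,4R)-N-[(1S,5S,6R)-5-hydroxy-2-oxo-5-[(E)-2-(tributylstannyl)ethenyl]-7-oxabicyclo[4.1.0]hept-3-en-3-yl]-4-methyloct-2-enamide | CCCC[C@@H](C)/C=C/C(=O)NC1=C[C@](O)(/C=C/[Sn](CCCC)(CCCC)CCCC)[C@@H]2O[C@@H]2C1=O | intermediate
29 | (2E,4R)-N-[(1S,5R,6R)-5-hydroxy-5-[(1E,3E,5E)-7-[(2-hydroxy-5-oxocyclopent-1-en-1-yl)amino]-7-oxohepta-1,3,5-trien-1-yl]-2-oxo-7-oxabicyclo[4.1.0]hept-3-en-3-yl]-4-methyloct-2-enamide | CCCC[C@@H](C)/C=C/C(=O)NC1=C[C@](O)(/C=C/C=C/C=C/C(=O)NC2=C(O)CCC2=O)[C@@H]2O[C@@H]2C1=O | target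

**Step count and risks**

Total step count: 19 (upper chain steps 1–4, lower chain steps 5–9, core and end game steps 10–19).
Longest linear sequence: 10 steps (steps 10–19, from 17 to 29).

Steps most likely to fail:

Step 16. The carbonate base and the warm reaction may cause Payne-type epoxide migration of the trans-hydroxy oxirane or general base degradation before the C–N coupling at the hindered α-iodoenone is complete. The fallback sets out from 25 and brings nitrogen in as azide under nearly neutral conditions, forming the amide bond afterwards. NaN3 with CuI, sodium ascorbate and N,N′-dimethylethylenediamine in EtOH–H2O at rt should give (1S,5S,6R)-3-azido-5-hydroxy-5-[(trimethylsilyl)ethynyl]-7-oxabicyclo[4.1.0]hept-3-en-2-one F1. Staudinger reduction (PPh3, THF–H2O) should then give (1S,5S,6R)-3-amino-5-hydroxy-5-[(trimethylsilyl)ethynyl]-7-oxabicyclo[4.1.0]hept-3-en-2-one F2. The acylating agent is made from aldehyde 7: Wittig reaction with ethyl (triphenylphosphoranylidene)acetate gives ethyl (R,E)-4-methyloct-2-enoate F3, saponification (LiOH) gives (R,E)-4-methyloct-2-enoic acid F4, and oxalyl chloride gives (R,E)-4-methyloct-2-enoyl chloride F5. Acylation of F2 with F5 (pyridine, CH2Cl2, 0 °C) comes back to the route at 26.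

Step 18. Tin may be delivered to the internal alkyne carbon, and palladium hydride may reduce the enone in competition with the hydrostannation. The fallback sets out from 27 and 16 and forms the same chain bond by Sonogashira coupling (PdCl2(PPh3)2, CuI, iPr2NH, THF, rt). This should give the dienyne (2E,4R)-N-[(1S,5S,6R)-5-hydroxy-5-[(3E,5E)-7-[(2-hydroxy-5-oxocyclopent-1-en-1-yl)amino]-7-oxohepta-3,5-dien-1-yn-1-yl]-2-oxo-7-oxabicyclo[4.1.0]hept-3-en-3-yl]-4-methyloct-2-enamide F6. Ruthenium-catalysed trans-hydrosilylation of the alkyne with benzyldimethylsilane ([Cp*Ru(MeCN)3]PF6, CH2Cl2, 0 °C) should give the vinylsilane (2E,4R)-N-[(1S,5S,6R)-5-[(1Z,3E,5E)-2-[benzyl(dimethyl)silyl]-7-[(2-hydroxy-5-oxocyclopent-1-en-1-yl)amino]-7-oxohepta-1,3,5-trien-1-yl]-5-hydroxy-2-oxo-7-oxabicyclo[4.1.0]hept-3-en-3-yl]-4-methyloct-2-enamide F7; either regioisomer of the trans adduct serves. Protodesilylation (TBAF, AcOH, THF, 0 °C) should give the E-alkene, so the route is rejoined at 29 and step 19 is not needed.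

Step 10. Enantioselectivity may be eroded by uncatalysed cycloaddition of the very reactive diene, and the Lewis acid may ionise the dimethyl ketal. The fallback sets out from 17 and moves the enantio-determining event to the epoxidation. Mono-epoxidation under chiral phase-transfer catalysis (t-BuOOH, NaOH, N-benzylcinchonidinium or N-benzylcinchoninium chloride, toluene, 0 °C; the pseudoenantiomer chosen for the configuration of F8) should give (1R,6S)-5,5-dimethoxy-7-oxabicyclo[4.1.0]hept-3-en-2-one F8. Thermal Diels–Alder reaction of F8 with 18 (toluene, rt to 60 °C), the diene adding endo to the face opposite the oxirane, comes back to the route at 20.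

Further compounds
F1 | step 16 | (1S,5S,6R)-3-azido-5-hydroxy-5-[(trimethylsilyl)ethynyl]-7-oxabicyclo[4.1.0]hept-3-en-2-one | C[Si](C)(C)C#C[C@]1(O)[C@@H]2O[C@@H]2C(=O)C(N=[N+]=[N-])=C1
F2 | step 16 | (1S,5S,6R)-3-amino-5-hydroxy-5-[(trimethylsilyl)ethynyl]-7-oxabicyclo[4.1.0]hept-3-en-2-one | C[Si](C)(C)C#C[C@]1(O)[C@@H]2O[C@@H]2C(=O)C(N)=C1
F3 | step 16 | ethyl (R,E)-4-methyloct-2-enoate | CCCC[C@@H](C)/C=C/C(=O)OCC
F4 | step 16 | (R,E)-4-methyloct-2-enoic acid | CCCC[C@@H](C)/C=C/C(O)=O
F5 | step 16 | (R,E)-4-methyloct-2-enoyl chloride | CCCC[C@@H](C)/C=C/C(Cl)=O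
F6 | step 18 | (2E,4R)-N-[(1S,5S,6R)-5-hydroxy-5-[(3E,5E)-7-[(2-hydroxy-5-oxocyclopent-1-en-1-yl)amino]-7-oxohepta-3,5-dien-1-yn-1-yl]-2-oxo-7-oxabicyclo[4.1.0]hept-3-en-3-yl]-4-methyloct-2-enamide | CCCC[C@@H](C)/C=C/C(=O)NC1=C[C@](O)(C#C/C=C/C=C/C(=O)NC3=C(O)CCC3=O)[C@@H]2O[C@@H]2C1=O
F7 | step 18 | (2E,4R)-N-[(1S,5S,6R)-5-[(1Z,3E,5E)-2-[benzyl(dimethyl)silyl]-7-[(2-hydroxy-5-oxocyclopent-1-en-1-yl)amino]-7-oxohepta-1,3,5-trien-1-yl]-5-hydroxy-2-oxo-7-oxabicyclo[4.1.0]hept-3-en-3-yl]-4-methyloct-2-enamide | CCCC[C@@H](C)/C=C/C(=O)NC1=C[C@](O)(/C=C(/C=C/C=C/C(=O)NC3=C(O)CCC3=O)[Si](C)(C)Cc4ccccc4)[C@@H]2O[C@@H]2C1=O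
F8 | step 10 | (1R,6S)-5,5-dimethoxy-7-oxabicyclo[4.1.0]hept-3-en-2-one | O=C1[C@@H]2O[C@@H]2C(OC)(OC)C=C1
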